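The upper ring is the dihydrobenzofuran bearing the guaiacyl group. The lower ring is the one fused to the hydroxypropyl arene.

1. **Cuts:** strip two benzyl ethers and return both CH2OH groups to CO2Me. Cut the lower ring at C3–C3a by a retro 1,2-aryl shift, which re-inserts the ester carbon as C4 of a six-membered chroman-4-one (flavanone). Cut C2–aryl of that flavanone (retro conjugate arylation of a chromone), treat the upper ring the same way, and cut the aryl–CH2 bond of the propanol chain.
2. **Enabling feature:** in the lower ring O1–C2–C3–C3a–C7a, C3 bears a one-carbon arm and is bonded to aryl carbon C3a, whose ortho neighbour C7a carries O1. The unit C3a–C3–C(arm) is the footprint of an aryl carbon that moved from a carbonyl carbon to its α-carbon, so the ring is a flavanone ring O1–C2–C3–C4–C4a–C8a that has pushed out C4.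
3. **Forward order:** the pyranone ring of bromochromone 4 comes first. Arylation and contraction give the upper ring, then Br becomes B(OH)2. A second portion of 4 receives the C3 chain, a second arylation joins the halves as a flavanone, and its contraction forms the lower ring last.
4. **Stereochemistry:** both C2 centres come from catalyst-controlled Pd/(S)-t-BuPyOx conjugate additions. Both C3 centres are relayed from C2 in the contractions (trans, also the thermodynamic epimer). The end game touches no stereocentre.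
5. **Helpers:** ring carbon C4 (kept as the CH2OH carbon), Br (handle for boron and for the chain), and benzyl ethers (removed in the last step).

Key step: step 8

Assumption: (S)-t-BuPyOx, (S)-4-tert-butyl-2-(pyridin-2-yl)-4,5-dihydrooxazole, is taken to give the (2R)-flavanone by analogy with its sense of induction on 3-substituted cyclohexenones. If the sense proves opposite, (R)-t-BuPyOx is used in steps 3 and 7 with no other change.
Assumption: compounds 1, 5 and 11 are catalogue chemicals.

Step 1
Reactants: 1 1-(2-hydroxy-3-methoxyphenyl)ethanone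
Product: 2 1-(5-bromo-2-hydroxy-3-methoxyphenyl)ethanone
Conditions: NBS, MeCN, 0 °C to rt
Reagents that add atoms: N-bromosuccinimide, O=C1CCC(=O)N1Br
Why: Electrophilic aromatic bromination, in which the free phenol directs to its open para position (C5) as in the bromination of o-vanillin, and NBS in MeCN avoids α-bromination of the ketone.

Step 2
Reactants: 2 1-(5-bromo-2-hydroxy-3-methoxyphenyl)ethanone
Product: 4 6-bromo-8-methoxy-4H-chromen-4-one, via enaminone 3 (not isolated)
Conditions: Me2NCH(OMe)2, toluene, 100 °C; then conc. HCl, CH2Cl2, 40 °C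
Reagents that add atoms: N,N-dimethylformamide dimethyl acetal, COC(OC)N(C)C
Why: Enaminone condensation followed by acid-induced addition–elimination of the phenol OH at the β-carbon is the standard chromone synthesis from 2'-hydroxyacetophenones.

Step 3
Reactants: 4 6-bromo-8-methoxy-4H-chromen-4-one; 5 [4-(benzyloxy)-3-methoxyphenyl]boronic acid
Product: 6 (2R)-2-[4-(benzyloxy)-3-methoxyphenyl]-6-bromo-8-methoxychroman-4-one
Conditions: Pd(OCOCF3)2 (5 mol %), (S)-t-BuPyOx (6 mol %), NH4PF6 (30 mol %), H2O (5 equiv), ClCH2CH2Cl, 60 °C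
Reagents that add atoms: none
Why: Palladium-catalysed asymmetric conjugate addition of an arylboronic acid to a chromone, in which the cationic divalent aryl-palladium species inserts C2=C3 on the face left open by the tert-butyl group (C2 set as R), protonolysis of the palladium enolate in a nearly neutral medium avoids retro-oxa-Michael racemisation, and the C–Br bond is spared because no zerovalent palladium lies on the cycle.

Step 4
Reactants: 6 (2R)-2-[4-(benzyloxy)-3-methoxyphenyl]-6-bromo-8-methoxychroman-4-one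
Product: 9 methyl (2R,3R)-2-[4-(benzyloxy)-3-methoxyphenyl]-5-bromo-7-methoxy-2,3-dihydro-1-benzofuran-3-carboxylate, via enol ether 7 (not isolated), via iodane ketal 8 (not isolated)
Conditions: PhI(OAc)2 (1.2 equiv), HC(OMe)3, H2SO4 (cat.), 0 °C to rt; aqueous work-up
Reagents that add atoms: trimethyl orthoformate, COC(OC)OC; water, O; PhI(OAc)2, CC(=O)OI(OC(C)=O)c1ccccc1 (its atoms stay only in 8)
Why: Oxidative 1,2-aryl shift with trivalent iodine in trimethyl orthoformate, the documented ring contraction of flavanones, in which iodine adds to C3 of 7 anti to the C2 aryl group and C4a migrates from C4 to C3 with inversion as PhI leaves from 8, so that C2 stays R and the new C3 centre is set trans (3R), the epimer also favoured at equilibrium.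

Step 5
Reactants: 9 methyl (2R,3R)-2-[4-(benzyloxy)-3-methoxyphenyl]-5-bromo-7-methoxy-2,3-dihydro-1-benzofuran-3-carboxylate
Product: 10 [(2R,3R)-2-[4-(benzyloxy)-3-methoxyphenyl]-7-methoxy-3-(methoxycarbonyl)-2,3-dihydro-1-benzofuran-5-yl]boronic acid
Conditions: B2(OH)4, PdCl(XPhos)(2'-aminobiphenyl-2-yl) (1 mol %), XPhos (2 mol %), KOAc, EtOH, 80 °C; aqueous work-up
Reagents that add atoms: tetrahydroxydiboron, OB(O)B(O)O
Why: Miyaura-type borylation with tetrahydroxydiboron gives the free boronic acid in one operation, KOAc being too weak a base to enolise the β-aryloxy ester, and it is placed after the contraction because a flavanone would racemise through its chalcone under acetate in hot ethanol.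

Step 6
Reactants: 4 6-bromo-8-methoxy-4H-chromen-4-one; 11 allyl benzyl ether
Product: 13 6-[3-(benzyloxy)propyl]-8-methoxy-4H-chromen-4-one, via alkylborane 12 (not isolated)
Conditions: 11, 9-BBN-H, THF, 0 °C to rt; then 4, PdCl2(dppf), aq K3PO4, DMF, 50 °C
Reagents that add atoms: 9-borabicyclo[3.3.1]nonane, B1C2CCCC1CCC2 (its boron and carbons stay only in 12)
Why: Anti-Markovnikov hydroboration of the terminal alkene followed by B-alkyl Suzuki–Miyaura coupling at the C6–Br bond, a reaction type that bromochromones tolerate with phosphate or carbonate bases, installs the three-carbon chain at its final oxidation level.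

Step 7
Reactants: 10 [(2R,3R)-2-[4-(benzyloxy)-3-methoxyphenyl]-7-methoxy-3-(methoxycarbonyl)-2,3-dihydro-1-benzofuran-5-yl]boronic acid; 13 6-[3-(benzyloxy)propyl]-8-methoxy-4H-chromen-4-one
Product: 14 methyl (2R,3R)-2-[4-(benzyloxy)-3-methoxyphenyl]-5-[(2R)-6-[3-(benzyloxy)propyl]-8-methoxy-4-oxochroman-2-yl]-7-methoxy-2,3-dihydro-1-benzofuran-3-carboxylate
Conditions: Pd(OCOCF3)2 (10 mol %), (S)-t-BuPyOx (12 mol %), NH4PF6 (30 mol %), H2O (5 equiv), ClCH2CH2Cl, 60 °C, 13 in slight excess
Reagents that add atoms: none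
Why: Same palladium-catalysed asymmetric conjugate addition as in step 3, in which the new C2 centre is set R by the ligand because the resident centres of 10 lie far from the boron-bearing carbon and should exert little bias, and the nearly neutral medium spares the ester and the configurationally labile flavanone.

Step 8
Reactants: 14 methyl (2R,3R)-2-[4-(benzyloxy)-3-methoxyphenyl]-5-[(2R)-6-[3-(benzyloxy)propyl]-8-methoxy-4-oxochroman-2-yl]-7-methoxy-2,3-dihydro-1-benzofuran-3-carboxylate
Product: 17 methyl (2R,3R)-2-[(2R,3R)-2-[4-(benzyloxy)-3-methoxyphenyl]-7-methoxy-3-(methoxycarbonyl)-2,3-dihydro-1-benzofuran-5-yl]-5-[3-(benzyloxy)propyl]-7-methoxy-2,3-dihydro-1-benzofuran-3-carboxylate, via enol ether 15 (not isolated), via iodane ketal 16 (not isolated)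
Conditions: PhI(OAc)2 (1.2 equiv), HC(OMe)3, H2SO4 (cat.), 0 °C to rt; aqueous work-up
Reagents that add atoms: trimethyl orthoformate, COC(OC)OC; water, O; PhI(OAc)2, CC(=O)OI(OC(C)=O)c1ccccc1 (its atoms stay only in 16)
Why: H2SO4/HC(OMe)3 convert the C4 ketone of the six-membered ring O1–C2–C3–C4–C4a–C8a into enol ether 15, PhI(OAc)2 adds to C3 anti to the equatorial C2 aryl group while methanol caps C4 to give the 2,3-trans iodane ketal 16, and loss of PhI is assisted by aryl carbon C4a, which moves from C4 to C3 and leaves a dimethoxycarbenium ion that ends as the methyl ester. The closest known reaction type is this one itself, the trivalent-iodine oxidative 1,2-aryl shift of aryl ketones in trimethyl orthoformate, documented for flavanones as a contraction to methyl trans-2-aryl-2,3-dihydrobenzofuran-3-carboxylates. The five-membered ring O1–C2–C3–C3a–C7a is closed through the new C3–C3a bond by a 1,2-shift via a bridged phenonium ion (3-exo-tet attack of C4a on C3, then cleavage of C4–C4a), so that C4 is extruded as the exocyclic carboxyl carbon. C2 is not involved and stays R, and the new centre C3 is controlled by C2, because anti delivery of iodine followed by inversion at C3 places the ester trans to the aryl group (3R), which is also the thermodynamic epimer. The step needs the C4a shift to win over the 2→3 shift of the electron-rich C2 aryl group (isoflavone path) and over elimination (flavone path), and this is secured in the diequatorial conformer of 16, where the C3–I bond is antiperiplanar to C4–C4a but not to C2–aryl, by the two ketal oxygens that take up the charge at C4 and by the ortho ring oxygen that raises the migratory aptitude of C4a. Chemoselectivity follows from the substrate, which holds only one enolisable ketone, no free OH, and esters and benzyl ethers that tolerate the oxidant and brief acid.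

Step 9
Reactants: 17 the diester of step 8
Product: 18 [(2R,3S)-2-[(2R,3S)-2-[4-(benzyloxy)-3-methoxyphenyl]-3-(hydroxymethyl)-7-methoxy-2,3-dihydro-1-benzofuran-5-yl]-5-[3-(benzyloxy)propyl]-7-methoxy-2,3-dihydro-1-benzofuran-3-yl]methanol
Conditions: LiAlH4, THF, 0 °C; aqueous work-up
Reagents that add atoms: none
Why: Ester reduction with LiAlH4, in which hydride addition to the two ester carbonyls at 0 °C outruns enolisation so that the C3 centres and the β-aryloxy C2–O bonds persist (the descriptor at C3 changes from R to S by priority only), the benzyl ethers are inert and the still masked phenol rules out quinone methide formation.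

Step 10
Reactants: 18 the bis-benzyl ether diol of step 9
Product: 19 4-[(2R,3S)-3-(hydroxymethyl)-5-[(2R,3S)-3-(hydroxymethyl)-5-(3-hydroxypropyl)-7-methoxy-2,3-dihydro-1-benzofuran-2-yl]-7-methoxy-2,3-dihydro-1-benzofuran-2-yl]-2-methoxyphenol (CNP0599161.1)
Conditions: H2 (1 atm), Pd/C, EtOAc/MeOH, rt
Reagents that add atoms: none
Why: Catalytic hydrogenolysis cleaves the aryl benzyl and the alkyl benzyl ether, while the cyclic benzylic C2–O bonds of 2-aryl-dihydrobenzofurans are known to persist under Pd/C at one atmosphere in neutral solvent, so no stereocentre is touched.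

**Compound list**

1 | 1-(2-hydroxy-3-methoxyphenyl)ethanone | CC(=O)c1cccc(OC)c1O | starting material
2 | 1-(5-bromo-2-hydroxy-3-methoxyphenyl)ethanone | CC(=O)c1cc(Br)cc(OC)c1O | intermediate
3 | (E)-1-(5-bromo-2-hydroxy-3-methoxyphenyl)-3-(dimethylamino)prop-2-en-1-one | CN(C)/C=C/C(=O)c1cc(Br)cc(OC)c1O | intermediate
4 | 6-bromo-8-methoxy-4H-chromen-4-one | O=c1ccoc2c(OC)cc(Br)cc12 | intermediate
5 | [4-(benzyloxy)-3-methoxyphenyl]boronic acid | COc1cc(B(O)O)ccc1OCc1ccccc1 | starting material
6 | (2R)-2-[4-(benzyloxy)-3-methoxyphenyl]-6-bromo-8-methoxychroman-4-one | COc1cc([C@@H]2Oc3c(OC)cc(Br)cc3C(=O)C2)ccc1OCc1ccccc1 | intermediate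
7 | (2R)-2-[4-(benzyloxy)-3-methoxyphenyl]-6-bromo-4,8-dimethoxy-2H-chromene | COc1cc([C@@H]2Oc3c(OC)cc(Br)cc3C(OC)=C2)ccc1OCc1ccccc1 | intermediate
8 | 2,3-trans-3-[acetoxy(phenyl)-λ3-iodanyl]-2-[4-(benzyloxy)-3-methoxyphenyl]-6-bromo-4,4,8-trimethoxychroman (iodine and C2 aryl group on opposite faces) | COc1cc([C@@H]2Oc3c(OC)cc(Br)cc3C(OC)(OC)[C@H]2I(OC(C)=O)c4ccccc4)ccc1OCc1ccccc1 | intermediate
9 | methyl (2R,3R)-2-[4-(benzyloxy)-3-methoxyphenyl]-5-bromo-7-methoxy-2,3-dihydro-1-benzofuran-3-carboxylate | COc1cc([C@@H]2Oc3c(OC)cc(Br)cc3[C@H]2C(=O)OC)ccc1OCc1ccccc1 | intermediate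
10 | [(2R,3R)-2-[4-(benzyloxy)-3-methoxyphenyl]-7-methoxy-3-(methoxycarbonyl)-2,3-dihydro-1-benzofuran-5-yl]boronic acid | COc1cc([C@@H]2Oc3c(OC)cc(B(O)O)cc3[C@H]2C(=O)OC)ccc1OCc1ccccc1 | intermediate
11 | allyl benzyl ether | C=CCOCc1ccccc1 | starting material
12 | 9-[3-(benzyloxy)propyl]-9-borabicyclo[3.3.1]nonane | C(CCB1C2CCCC1CCC2)OCc1ccccc1 | intermediate
13 | 6-[3-(benzyloxy)propyl]-8-methoxy-4H-chromen-4-one | O=c1ccoc2c(OC)cc(CCCOCc3ccccc3)cc12 | intermediate
14 | methyl (2R,3R)-2-[4-(benzyloxy)-3-methoxyphenyl]-5-[(2R)-6-[3-(benzyloxy)propyl]-8-methoxy-4-oxochroman-2-yl]-7-methoxy-2,3-dihydro-1-benzofuran-3-carboxylate | COc1cc([C@@H]2Oc3c(OC)cc([C@@H]4Oc5c(OC)cc(CCCOCc6ccccc6)cc5C(=O)C4)cc3[C@H]2C(=O)OC)ccc1OCc1ccccc1 | intermediate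
15 | methyl (2R,3R)-2-[4-(benzyloxy)-3-methoxyphenyl]-5-[(2R)-6-[3-(benzyloxy)propyl]-4,8-dimethoxy-2H-chromen-2-yl]-7-methoxy-2,3-dihydro-1-benzofuran-3-carboxylate | COc1cc([C@@H]2Oc3c(OC)cc([C@@H]4Oc5c(OC)cc(CCCOCc6ccccc6)cc5C(OC)=C4)cc3[C@H]2C(=O)OC)ccc1OCc1ccccc1 | intermediate
16 | 2,3-trans 3-[acetoxy(phenyl)-λ3-iodanyl]-4,4-dimethoxychroman derived from 15 (iodine and C2 aryl group on opposite faces) | COc1cc([C@@H]2Oc3c(OC)cc([C@@H]4Oc5c(OC)cc(CCCOCc6ccccc6)cc5C(OC)(OC)[C@H]4I(OC(C)=O)c7ccccc7)cc3[C@H]2C(=O)OC)ccc1OCc1ccccc1 | intermediate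
17 | methyl (2R,3R)-2-[(2R,3R)-2-[4-(benzyloxy)-3-methoxyphenyl]-7-methoxy-3-(methoxycarbonyl)-2,3-dihydro-1-benzofuran-5-yl]-5-[3-(benzyloxy)propyl]-7-methoxy-2,3-dihydro-1-benzofuran-3-carboxylate | COc1cc([C@@H]2Oc3c(OC)cc([C@@H]4Oc5c(OC)cc(CCCOCc6ccccc6)cc5[C@H]4C(=O)OC)cc3[C@H]2C(=O)OC)ccc1OCc1ccccc1 | intermediate
18 | [(2R,3S)-2-[(2R,3S)-2-[4-(benzyloxy)-3-methoxyphenyl]-3-(hydroxymethyl)-7-methoxy-2,3-dihydro-1-benzofuran-5-yl]-5-[3-(benzyloxy)propyl]-7-methoxy-2,3-dihydro-1-benzofuran-3-yl]methanol | COc1cc([C@@H]2Oc3c(OC)cc([C@@H]4Oc5c(OC)cc(CCCOCc6ccccc6)cc5[C@H]4CO)cc3[C@H]2CO)ccc1OCc1ccccc1 | intermediate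
19 | 4-[(2R,3S)-3-(hydroxymethyl)-5-[(2R,3S)-3-(hydroxymethyl)-5-(3-hydroxypropyl)-7-methoxy-2,3-dihydro-1-benzofuran-2-yl]-7-methoxy-2,3-dihydro-1-benzofuran-2-yl]-2-methoxyphenol | COc1cc([C@@H]2Oc3c(OC)cc([C@@H]4Oc5c(OC)cc(CCCO)cc5[C@H]4CO)cc3[C@H]2CO)ccc1O | target

Total step count: 10.
Longest linear sequence: 9 steps (1 → 2 → 4 → 6 → 9 → 10 → 14 → 17 → 18 → 19; step 6 is the side branch).

**Steps most likely to fail**

**Step 8.**
- What may go wrong: a competing 2→3 shift of the very electron-rich C2 aryl group; dehydrogenation of the pyranone ring; acid-induced ionisation of the para-oxygenated benzylic C2–O bond with epimerisation at C2; over-oxidation of the alkoxyarenes.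
- The fallback sets out from 14 and comes back at 17. It keeps the contraction but makes it non-oxidative and free of strong acid.
- Condensation of the only enolisable CH2 (C3) with Me2NCH(OMe)2 in warm toluene should give the 3-(dimethylaminomethylene)flavanone F1.
- Neutral diazo transfer with tosyl azide (cycloaddition, then fragmentation) should give the 3-diazoflavanone F2.
- Irradiation at 365 nm in MeOH triggers a Wolff rearrangement, in which C4a again migrates from C4 to C3 to give the ring-contracted ketene F3.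
- Methanol adds to the ketene. Protonation from the face away from the aryl group should first give mainly the cis ester F4, which is equilibrated with DBU in CH2Cl2 to the trans ester 17.

**Step 7.**
- What may go wrong: protodeboronation or homocoupling of the electron-rich, precious boronic acid faster than insertion; incomplete facial selectivity.
- The fallback sets out from 9 and 2 (with alkylborane 12 from step 6) and comes back at 14. It uses no boronic acid.
- Reductive carbonylation of 9 (Pd(OAc)2, P(1-adamantyl)2(n-Bu), TMEDA, CO/H2, toluene, 100 °C) should give the 5-formyl dihydrobenzofuran ester F5.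
- B-alkyl Suzuki–Miyaura coupling of 2 with 12 (PdCl2(dppf), aq K3PO4) should give the chain-bearing 2'-hydroxyacetophenone F6.
- A Kabbe-type condensation of F5 with F6 (pyrrolidine, MeOH, 50 °C) passes through the 2'-hydroxychalcone F7 and closes by oxa-Michael addition.
- No useful bias at the new centre is expected. Because the upper half is a single enantiomer, 14 and its C2 epimer, the (2S)-flavanone F8, are diastereomers that can be separated by chromatography.
- F8 is returned to the same amine conditions, re-equilibrated through F7 and recycled.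

**Step 3.**
- What may go wrong: sluggish insertion into the 8-methoxy-substituted chromone; erosion of enantioselectivity; attack on the C–Br bond by adventitious zerovalent palladium.
- The fallback sets out from 2 and comes back at 6.
- Claisen–Schmidt condensation of 2 with commercial 4-(benzyloxy)-3-methoxybenzaldehyde (KOH, EtOH, rt) should give the 2'-hydroxychalcone F9.
- NaOAc in refluxing EtOH closes it to the racemic flavanone F10.
- A Noyori-type transfer-hydrogenative kinetic resolution (RuCl[(S,S)-TsDPEN](p-cymene), HCO2H/Et3N, rt, stopped near half conversion) should reduce the (2S) enantiomer to the cis-(2S,4S)-flavan-4-ol F11. It leaves (2R)-6, which is separated by chromatography.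

Step 4 has the same failure modes as step 8 in a milder form, since its substrate is of the type on which this contraction is best documented. It is therefore ranked fourth.

**Further compounds**

F1 | step 8 | methyl (2R,3R)-2-[4-(benzyloxy)-3-methoxyphenyl]-5-[(2S,3E)-6-[3-(benzyloxy)propyl]-3-(dimethylaminomethylene)-8-methoxy-4-oxochroman-2-yl]-7-methoxy-2,3-dihydro-1-benzofuran-3-carboxylate | COc1cc([C@@H]2Oc3c(OC)cc([C@@H]4Oc5c(OC)cc(CCCOCc6ccccc6)cc5C(=O)/C4=C/N(C)C)cc3[C@H]2C(=O)OC)ccc1OCc1ccccc1
F2 | step 8 | 3-diazo derivative of flavanone 14 | COc1cc([C@@H]2Oc3c(OC)cc([C@@H]4Oc5c(OC)cc(CCCOCc6ccccc6)cc5C(=O)C4=[N+]=[N-])cc3[C@H]2C(=O)OC)ccc1OCc1ccccc1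
F3 | step 8 | ring-contracted ketene (2-aryl-3-(oxomethylidene)-2,3-dihydrobenzofuran) | COc1cc([C@@H]2Oc3c(OC)cc([C@@H]4Oc5c(OC)cc(CCCOCc6ccccc6)cc5C4=C=O)cc3[C@H]2C(=O)OC)ccc1OCc1ccccc1
F4 | step 8 | lower-ring 2,3-cis epimer of diester 17 | COc1cc([C@@H]2Oc3c(OC)cc([C@@H]4Oc5c(OC)cc(CCCOCc6ccccc6)cc5[C@@H]4C(=O)OC)cc3[C@H]2C(=O)OC)ccc1OCc1ccccc1
F5 | step 7 | methyl (2R,3R)-2-[4-(benzyloxy)-3-methoxyphenyl]-5-formyl-7-methoxy-2,3-dihydro-1-benzofuran-3-carboxylate | COc1cc([C@@H]2Oc3c(OC)cc(C=O)cc3[C@H]2C(=O)OC)ccc1OCc1ccccc1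
F6 | step 7 | 1-[5-[3-(benzyloxy)propyl]-2-hydroxy-3-methoxyphenyl]ethanone | CC(=O)c1cc(CCCOCc2ccccc2)cc(OC)c1O
F7 | step 7 | (E)-2'-hydroxychalcone from F5 and F6 | COc1cc([C@@H]2Oc3c(OC)cc(/C=C/C(=O)c4cc(CCCOCc5ccccc5)cc(OC)c4O)cc3[C@H]2C(=O)OC)ccc1OCc1ccccc1
F8 | step 7 | (2S)-chromanone epimer of 14 | COc1cc([C@@H]2Oc3c(OC)cc([C@H]4Oc5c(OC)cc(CCCOCc6ccccc6)cc5C(=O)C4)cc3[C@H]2C(=O)OC)ccc1OCc1ccccc1
F9 | step 3 | (E)-3-[4-(benzyloxy)-3-methoxyphenyl]-1-(5-bromo-2-hydroxy-3-methoxyphenyl)prop-2-en-1-one | COc1cc(/C=C/C(=O)c2cc(Br)cc(OC)c2O)ccc1OCc1ccccc1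
F10 | step 3 | racemic 2-[4-(benzyloxy)-3-methoxyphenyl]-6-bromo-8-methoxychroman-4-one | COc1cc(C2Oc3c(OC)cc(Br)cc3C(=O)C2)ccc1OCc1ccccc1
F11 | step 3 | (2S,4S)-2-[4-(benzyloxy)-3-methoxyphenyl]-6-bromo-8-methoxychroman-4-ol | COc1cc([C@H]2Oc3c(OC)cc(Br)cc3[C@@H](O)C2)ccc1OCc1ccccc1
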